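The plan cuts two bonds at C6 of the acetoxycyclohexene ring: the tetrasubstituted C5=C6 double bond and the C6–C7 bond to the alkyne. The key step exploits the 1,4-relation between the carbinol carbon C3 and C6 across this ring. In the precursor the C3 oxygen acylates C6, giving an enantiopure α,α-dimethyl-γ-butyrolactone whose side chain carries a phosphonium group at C5. In one flask a lithium dienynyl acetylide adds to the lactone carbonyl, the lactolate opens, and an intramolecular Wittig reaction exchanges the lactone for the carbocycle. Acetic anhydride then caps the C3 oxygen. Epoxide and butenolide are completed beforehand, and two Suzuki couplings finish the polyene.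

Key step: step 17

Remark on numbering: in the acetoxycyclohexene ring C1 = CMe2, C2 = CH2, C3 = CHOAc, C4 = CH2, C5 = C(CH3)=, C6 = =C(alkynyl), and C7≡C8 is the alkyne. Primed numbers (C1'–C7') denote the same positions of the epoxycyclohexane end.
Assumption: compounds 1, 10, 13, 17 and 20 and all named reagents (including bis(pinacolato)borylmethane and (dichloromethyl)boronic acid pinacol ester) are taken as commercial.

Step 1
Reactants: 1 (−)-actinol, (4R,6R)-4-hydroxy-2,2,6-trimethylcyclohexan-1-one
Product: 2 (4R,6R)-4-[(tert-butyldimethylsilyl)oxy]-2,2,6-trimethylcyclohexan-1-one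
Conditions: TBSCl, imidazole, DMF, 23 °C
Reagents that add atoms: tert-butyldimethylsilyl chloride, CC(C)(C)[Si](C)(C)Cl
Why: Standard imidazole-promoted O-silylation masks the only O–H before the amide base of step 2 and touches no stereocentre.

Step 2
Reactants: 2 silyl ether of actinol
Product: 3 (4R)-4-[(tert-butyldimethylsilyl)oxy]-2,6,6-trimethylcyclohex-1-en-1-yl trifluoromethanesulfonate
Conditions: LDA, THF, −78 °C; PhNTf2, −78 → 23 °C
Reagents that add atoms: N-phenylbis(trifluoromethanesulfonimide), FC(F)(F)S(=O)(=O)N(c1ccccc1)S(=O)(=O)C(F)(F)F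
Why: C2 is quaternary, so LDA can enolise the ketone only towards C6, and O-triflation of that enolate (enol triflate synthesis) gives a single tetrasubstituted enol triflate, erasing C6 and leaving the C4 stereocentre untouched.

Step 3
Reactants: 3 enol triflate
Product: 4 methyl (4R)-4-[(tert-butyldimethylsilyl)oxy]-2,6,6-trimethylcyclohex-1-ene-1-carboxylate
Conditions: Pd(PPh3)4 (cat.), CO (1 atm), Et3N, MeOH–DMF, 60 °C
Reagents that add atoms: carbon monoxide, [C-]#[O+]; methanol, CO
Why: Palladium-catalysed methoxycarbonylation of an enol triflate (oxidative addition, CO insertion, methanolysis) attaches C7' under conditions that spare the silyl ether.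

Step 4
Reactants: 4 unsaturated ester
Product: 5 [(4R)-4-[(tert-butyldimethylsilyl)oxy]-2,6,6-trimethylcyclohex-1-en-1-yl]methanol
Conditions: DIBAL-H (2.5 equiv), CH2Cl2, −78 → 0 °C; Rochelle salt
Reagents that add atoms: none
Why: DIBAL-H reduces the hindered conjugated ester in the 1,2-sense to the allylic alcohol that the directed epoxidation needs.

Step 5
Reactants: 5 allylic alcohol
Product: 6 [(1R,4S,6R)-4-[(tert-butyldimethylsilyl)oxy]-2,2,6-trimethyl-7-oxabicyclo[4.1.0]heptan-1-yl]methanol (epoxide anti to the silyloxy group)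
Conditions: Ti(OiPr)4 (20 mol%), D-(−)-DET (24 mol%), TBHP, 4 Å MS, CH2Cl2, −20 °C
Reagents that add atoms: tert-butyl hydroperoxide, CC(C)(C)OO
Why: In this Katsuki–Sharpless asymmetric epoxidation the titanium–D-(−)-tartrate complex bound to the allylic hydroxyl delivers oxygen to the face of the C5'=C6' bond anti to the silyloxy group, so reagent control sets both epoxide carbons (5'R,6'S in the target) at once.

Step 6
Reactants: 6 epoxy alcohol
Product: 7 (1S,4S,6R)-4-[(tert-butyldimethylsilyl)oxy]-2,2,6-trimethyl-7-oxabicyclo[4.1.0]heptane-1-carbaldehyde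
Conditions: TPAP (5 mol%), NMO, 4 Å MS, CH2Cl2, 23 °C
Reagents that add atoms: none
Why: The Ley–Griffith oxidation is neutral and stops at the non-enolisable aldehyde without opening the epoxide or cleaving the silyl ether.

Step 7
Reactants: 7 epoxy aldehyde
Product: 8 2-{(E)-2-[(1S,4S,6R)-4-[(tert-butyldimethylsilyl)oxy]-2,2,6-trimethyl-7-oxabicyclo[4.1.0]heptan-1-yl]ethenyl}-4,4,5,5-tetramethyl-1,3,2-dioxaborolane
Conditions: CH2(Bpin)2, LiTMP (TMP + n-BuLi), THF, 0 °C; then 7, −78 → 23 °C
Reagents that add atoms: bis(pinacolato)borylmethane, CC1(C)OB(CB2OC(C)(C)C(C)(C)O2)OC1(C)C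
Why: In this boron–Wittig olefination lithiated bis(boryl)methane adds to the aldehyde and syn B–O elimination from the less crowded adduct gives the (E)-vinylboronate, with no low-valent metal that could open the adjacent epoxide.

Step 8
Reactants: 8 silylated vinylboronate
Product: 9 (1R,3S,6S)-1,5,5-trimethyl-6-[(E)-2-(4,4,5,5-tetramethyl-1,3,2-dioxaborolan-2-yl)ethenyl]-7-oxabicyclo[4.1.0]heptan-3-ol
Conditions: TBAF, AcOH (1:1), THF, 23 °C
Reagents that add atoms: none
Why: Buffered fluoride cleaves the Si–O bond while the epoxide and the pinacol boronate, which binds fluoride only reversibly, are kept.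

Step 9
Reactants: 10 (E)-3-methylpent-2-en-4-yn-1-ol
Product: 11 (E)-3-methylpent-2-en-4-ynal
Conditions: MnO2 (excess), CH2Cl2, 23 °C, dark
Reagents that add atoms: none
Why: MnO2 oxidises the allylic alcohol selectively to the enal with retention of the E geometry and leaves the terminal alkyne alone.

Step 10
Reactants: 11 enynal
Product: 12 2-[(1E,3E)-4-methylhexa-1,3-dien-5-yn-1-yl]-4,4,5,5-tetramethyl-1,3,2-dioxaborolane
Conditions: CrCl2 (8 equiv), LiI (4 equiv), Cl2CHBpin (2 equiv), THF, 23 °C
Reagents that add atoms: (dichloromethyl)boronic acid pinacol ester, ClC(Cl)B1OC(C)(C)C(C)(C)O1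
Why: In this Takai–Utimoto olefination the gem-dichromium species from the (dihalomethyl)boronate adds to the aldehyde and eliminates to the (E)-alkenylboronate, and Cr(II) tolerates the terminal alkyne.

Step 11
Reactants: 13 propiolic acid
Product: 14 (E)-2,3-dibromoacrylic acid
Conditions: Br2, CHCl3, 0 → 23 °C, dark
Reagents that add atoms: bromine, BrBr
Why: Electrophilic anti-addition of bromine across the triple bond gives the (E)-dibromide, which places the β-bromine cis to the carboxyl group as step 12 requires.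

Step 12
Reactants: 12 dienynyl boronate; 14 (E)-2,3-dibromoacrylic acid
Product: 16 (5Z)-3-bromo-5-[(2E,4E)-2-methyl-5-(4,4,5,5-tetramethyl-1,3,2-dioxaborolan-2-yl)penta-2,4-dien-1-ylidene]furan-2(5H)-one, via bromoenynoic acid 15 (not isolated)
Conditions: Pd(PPh3)4 (5 mol%), CuI (5 mol%), Et3N, MeCN, 23 °C, Ar, dark
Reagents that add atoms: none
Why: In this tandem Sonogashira coupling/5-exo-dig lactonisation of a β-haloacrylic acid the β-C–Br bond (a vinylogous acyl bromide) reacts before the α-C–Br bond, anti-oxymetallation of the alkyne of 15 by the cis carboxylate followed by protonolysis gives the (Z)-ylidene butenolide, and the boronate stays inert without an oxygen base.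

Step 13
Reactants: 17 methyl 2,2-dimethylpent-4-enoate
Product: 18 methyl 2,2-dimethyl-3-(oxiran-2-yl)propanoate (racemic)
Conditions: mCPBA, CH2Cl2, 0 → 23 °C
Reagents that add atoms: 3-chloroperoxybenzoic acid, OOC(=O)c1cccc(Cl)c1
Why: Prilezhaev epoxidation of the only alkene gives the racemic terminal epoxide.

Step 14
Reactants: 18 racemic epoxide
Product: 19 methyl 2,2-dimethyl-3-[(2S)-oxiran-2-yl]propanoate
Conditions: (S,S)-(salen)Co(III)OAc (0.5 mol%), H2O (0.55 equiv), THF (minimum), 0 → 23 °C; distillation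
Reagents that add atoms: none
Why: In the Jacobsen hydrolytic kinetic resolution the (S,S)-cobalt–salen catalyst hydrolyses the (R)-epoxide selectively, so the unreacted (S)-epoxide carries the future C3 stereocentre as a single enantiomer.

Step 15
Reactants: 19 (S)-epoxy ester; 20 ethyltriphenylphosphonium bromide
Product: 23 {(2RS)-1-[(2S)-4,4-dimethyl-5-oxooxolan-2-yl]propan-2-yl}triphenylphosphonium bromide, via ethylidene ylide 21 (not isolated), via oxido phosphonium betaine 22 (not isolated)
Conditions: 20, n-BuLi (1.0 equiv), THF, 0 °C; 19, 0 → 40 °C; then 48% aq HBr, 0 °C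
Reagents that add atoms: hydrogen bromide, Br
Why: A non-stabilised ylide opens a terminal epoxide at its CH2 terminus (first stage of the known epoxide-to-γ-oxido-ylide homologation), alkoxide 22 lactonises onto the gem-dimethyl ester (Thorpe–Ingold effect) and HBr returns any ylide to the salt; the C3–O bond is not touched, so the configuration of 19 is retained, and the new C5 centre is left as a mixture because step 17 erases it.

Step 16
Reactants: 11 enynal
Product: 24 (3E,5E)-6-iodo-3-methylhexa-3,5-dien-1-yne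
Conditions: CrCl2 (6 equiv), CHI3 (2 equiv), dioxane–THF 6:1, 0 °C, dark
Reagents that add atoms: iodoform, IC(I)I
Why: The Takai olefination converts the enal into the (E)-iodoalkene by elimination from the gem-dichromium adduct and tolerates the terminal alkyne.

Step 17
Reactants: 23 lactone phosphonium bromide; 24 iododienyne
Product: 29 (1R)-4-[(3E,5E)-6-iodo-3-methylhexa-3,5-dien-1-yn-1-yl]-3,5,5-trimethylcyclohex-3-en-1-yl acetate, via lactone ylide 25 (not isolated), via lithium acetylide 26 (not isolated), via oxido ynone ylide 27 (not isolated), via lithium cyclohexenolate 28 (not isolated)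
Conditions: 23, LiHMDS (1.0 equiv), THF, −78 °C; 24, LiHMDS (1.05 equiv), THF, −78 °C; combine, −78 → 23 °C, dark; then Ac2O, DMAP (cat.), 0 °C
Reagents that add atoms: acetic anhydride, CC(=O)OC(C)=O
Why: Proposed new method: LiHMDS converts 23 into ylide 25 and 24 into acetylide 26; 26 adds once to the lactone carbonyl C6, the lithium lactolate opens on warming to the γ-oxido ynone ylide 27, and the ylide carbon C5 attacks the ynone carbonyl to give a ring-fused oxaphosphetane that loses Ph3P=O, leaving the C5=C6 enyne of 28, which Ac2O acetylates. The closest known reaction types are the addition of lithium acetylides to γ-lactones, the Wittig olefination of lactols through their open hydroxy-carbonyl form, the γ-oxido-ylide route from epoxides to homoallylic alcohols and the intramolecular Wittig synthesis of cycloalkenes; only their union in one flask and the tetrasubstituted enyne product go beyond them. The cyclohexene closes by 6-exo-trig attack of C5 on C6 followed by [2+2] cycloreversion, so the new double bond is necessarily endocyclic and no E/Z question arises. No stereocentre is created: C3 comes from epoxide 19 and its C–O bond is never broken, while the epimeric C5 centre of 23 is erased in the ylide. The step needs single addition of 26 (secured by the persistent lactolate and the fast intramolecular trap of the ynone), 1,2- rather than 1,4-attack on the ynone (1,4-attack would need an eight-membered ring), no enolisation (C1 is quaternary) and survival of the (E)-iodoalkene (no hydrogen anti to iodine, amide base only, no alkyllithium).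

Step 18
Reactants: 16 bromobutenolide boronate; 29 cyclohexenyl iododienyne acetate
Product: 30 (1R)-4-{(3E,5E,7E,9E)-11-[(2Z)-4-bromo-5-oxofuran-2(5H)-ylidene]-3,10-dimethylundeca-3,5,7,9-tetraen-1-yn-1-yl}-3,5,5-trimethylcyclohex-3-en-1-yl acetate
Conditions: PdCl2(dppf)·CH2Cl2 (5 mol%), K3PO4 (2 M aq), THF, 23 °C, Ar, dark; 29 in slight excess
Reagents that add atoms: none
Why: This Suzuki–Miyaura coupling proceeds with retention at both alkenyl carbons, and oxidative addition into the alkenyl C–I bond of 29 is much faster than into the α-C–Br bond of 16, which favours cross-coupling over self-coupling of 16 and keeps the bromide for step 19.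

Step 19
Reactants: 30 bromobutenolide polyene; 9 epoxy vinylboronate
Product: 31 target (pyrrhoxanthin, CNP0337675.1)
Conditions: Pd(OAc)2 (5 mol%), SPhos (10 mol%), K3PO4 (2 M aq), THF, 30 °C, Ar, dark
Reagents that add atoms: none
Why: A second Suzuki–Miyaura coupling, now at the remaining α-bromobutenolide with a more active biarylphosphine catalyst, joins the (E)-vinylboronate with retention and tolerates the free hydroxyl, the acetate and the epoxide.

Compound list
1 | (4R,6R)-4-hydroxy-2,2,6-trimethylcyclohexan-1-one ((−)-actinol) | C[C@@H]1C[C@@H](O)CC(C)(C)C1=O | starting material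
2 | (4R,6R)-4-[(tert-butyldimethylsilyl)oxy]-2,2,6-trimethylcyclohexan-1-one | C[C@@H]1C[C@@H](O[Si](C)(C)C(C)(C)C)CC(C)(C)C1=O | intermediate
3 | (4R)-4-[(tert-butyldimethylsilyl)oxy]-2,6,6-trimethylcyclohex-1-en-1-yl triflate | FC(F)(F)S(=O)(=O)OC1=C(C)C[C@@H](O[Si](C)(C)C(C)(C)C)CC1(C)C | intermediate
4 | methyl (4R)-4-[(tert-butyldimethylsilyl)oxy]-2,6,6-trimethylcyclohex-1-ene-1-carboxylate | COC(=O)C1=C(C)C[C@@H](O[Si](C)(C)C(C)(C)C)CC1(C)C | intermediate
5 | [(4R)-4-[(tert-butyldimethylsilyl)oxy]-2,6,6-trimethylcyclohex-1-en-1-yl]methanol | OCC1=C(C)C[C@@H](O[Si](C)(C)C(C)(C)C)CC1(C)C | intermediate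
6 | [(1R,4S,6R)-4-[(tert-butyldimethylsilyl)oxy]-2,2,6-trimethyl-7-oxabicyclo[4.1.0]heptan-1-yl]methanol | OC[C@@]12O[C@]1(C)C[C@@H](O[Si](C)(C)C(C)(C)C)CC2(C)C | intermediate
7 | (1S,4S,6R)-4-[(tert-butyldimethylsilyl)oxy]-2,2,6-trimethyl-7-oxabicyclo[4.1.0]heptane-1-carbaldehyde | O=C[C@@]12O[C@]1(C)C[C@@H](O[Si](C)(C)C(C)(C)C)CC2(C)C | intermediate
8 | (E)-vinylboronate of the silylated epoxycyclohexane, (1S,4S,6R) | CC1(C)OB(/C=C/[C@@]23O[C@]2(C)C[C@@H](O[Si](C)(C)C(C)(C)C)CC3(C)C)OC1(C)C | intermediate
9 | (1R,3S,6S)-1,5,5-trimethyl-6-[(E)-2-(pinacolboryl)ethenyl]-7-oxabicyclo[4.1.0]heptan-3-ol | CC1(C)OB(/C=C/[C@@]23O[C@]2(C)C[C@@H](O)CC3(C)C)OC1(C)C | intermediate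
10 | (E)-3-methylpent-2-en-4-yn-1-ol | C#C/C(C)=C/CO | starting material
11 | (E)-3-methylpent-2-en-4-ynal | C#C/C(C)=C/C=O | intermediate
12 | 2-[(1E,3E)-4-methylhexa-1,3-dien-5-yn-1-yl]-4,4,5,5-tetramethyl-1,3,2-dioxaborolane | C#C/C(C)=C/C=C/B1OC(C)(C)C(C)(C)O1 | intermediate
13 | propiolic acid | C#CC(=O)O | starting material
14 | (E)-2,3-dibromoacrylic acid | OC(=O)/C(Br)=C\Br | intermediate
15 | 2-bromo-2-en-4-ynoic acid from 12 and 14 (alkynyl group cis to CO2H) | OC(=O)/C(Br)=C\C#C/C(C)=C/C=C/B1OC(C)(C)C(C)(C)O1 | intermediate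
16 | (5Z)-3-bromo-5-[(2E,4E)-2-methyl-5-(pinacolboryl)penta-2,4-dien-1-ylidene]furan-2(5H)-one | CC1(C)OB(/C=C/C=C(C)/C=C2C=C(Br)C(=O)O/2)OC1(C)C | intermediate
17 | methyl 2,2-dimethylpent-4-enoate | C=CCC(C)(C)C(=O)OC | starting material
18 | methyl 2,2-dimethyl-3-(oxiran-2-yl)propanoate (racemic) | COC(=O)C(C)(C)CC1CO1 | intermediate
19 | methyl 2,2-dimethyl-3-[(2S)-oxiran-2-yl]propanoate | COC(=O)C(C)(C)C[C@H]1CO1 | intermediate
20 | ethyltriphenylphosphonium bromide | CC[P+](c1ccccc1)(c1ccccc1)c1ccccc1.[Br-] | starting material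
21 | ethylidenetriphenylphosphorane | CC=P(c1ccccc1)(c1ccccc1)c1ccccc1 | intermediate
22 | γ-oxido phosphonium betaine, (S) at the alkoxide carbon | COC(=O)C(C)(C)C[C@H]([O-])CC(C)[P+](c1ccccc1)(c1ccccc1)c1ccccc1 | intermediate
23 | {(2RS)-1-[(2S)-4,4-dimethyl-5-oxooxolan-2-yl]propan-2-yl}triphenylphosphonium bromide | O=C1O[C@H](CC(C)[P+](c2ccccc2)(c2ccccc2)c2ccccc2)CC1(C)C.[Br-] | intermediate
24 | (3E,5E)-6-iodo-3-methylhexa-3,5-dien-1-yne | C#C/C(C)=C/C=C/I | intermediate
25 | ylide of 23 | O=C1O[C@H](CC(C)=P(c2ccccc2)(c2ccccc2)c2ccccc2)CC1(C)C | intermediate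
26 | lithium acetylide of 24 | [Li]C#C/C(C)=C/C=C/I | intermediate
27 | lithium γ-oxido ynone ylide (open form of the lactolate) | [Li+].[O-][C@H](CC(C)=P(c1ccccc1)(c1ccccc1)c1ccccc1)CC(C)(C)C(=O)C#C/C(C)=C/C=C/I | intermediate
28 | lithium (1R)-4-[(3E,5E)-6-iodo-3-methylhexa-3,5-dien-1-yn-1-yl]-3,5,5-trimethylcyclohex-3-en-1-olate | [Li+].[O-][C@@H]1CC(C)=C(C#C/C(C)=C/C=C/I)C(C)(C)C1 | intermediate
29 | (1R)-4-[(3E,5E)-6-iodo-3-methylhexa-3,5-dien-1-yn-1-yl]-3,5,5-trimethylcyclohex-3-en-1-yl acetate | CC(=O)O[C@@H]1CC(C)=C(C#C/C(C)=C/C=C/I)C(C)(C)C1 | intermediate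
30 | α-bromobutenolide polyene carrying the acetoxycyclohexene ring | CC(=O)O[C@@H]1CC(C)=C(C#C/C(C)=C/C=C/C=C/C=C(C)/C=C2C=C(Br)C(=O)O/2)C(C)(C)C1 | intermediate
31 | pyrrhoxanthin (CNP0337675.1) | CC(=O)O[C@@H]1CC(C)=C(C#C/C(C)=C/C=C/C=C/C=C(C)/C=C2C=C(/C=C/[C@@]34O[C@]3(C)C[C@@H](O)CC4(C)C)C(=O)O/2)C(C)(C)C1 | target

Total step count: 19. Longest linear sequence: 9 steps (steps 1–8, then step 19).

Steps most likely to fail

**Step 17 (labelled).**
- Risks: the acetylide may add too slowly to the α,α-dimethyl lactone. Meanwhile the ylide may be lost by proton transfer or by attack on its own lactone carbonyl. The crowded oxaphosphetane may also form too slowly for a clean olefination.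
- Fallback: it separates ring closure from alkene formation by Horner–Wittig chemistry (known reactions only). It sets out from 19 and comes back at 29.
- Lithiated ethyldiphenylphosphine oxide (n-BuLi, THF, −78 °C) opens 19 at the CH2 terminus. Acidic work-up gives the lactone phosphine oxide (5S)-5-[2-(diphenylphosphoryl)propyl]-3,3-dimethyloxolan-2-one F1.
- LDA (2 equiv) regenerates the phosphinoyl carbanion. It is C-acylated by the lactone carbonyl and so closes the carbocycle as the β-keto phosphine oxide (4S)-2-(diphenylphosphoryl)-4-hydroxy-2,6,6-trimethylcyclohexan-1-one F2.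
- Acetylide 26 (2.2 equiv) adds to the ketone from the face away from the Ph2P(O) group. This gives the β-hydroxy phosphine oxide (4S)-2-(diphenylphosphoryl)-1-[(3E,5E)-6-iodo-3-methylhexa-3,5-dien-1-yn-1-yl]-2,6,6-trimethylcyclohexane-1,4-diol F3, in which the tertiary hydroxyl and the phosphinoyl group are cis.
- NaH in DMF then effects syn-elimination of diphenylphosphinate to (1R)-4-[(3E,5E)-6-iodo-3-methylhexa-3,5-dien-1-yn-1-yl]-3,5,5-trimethylcyclohex-3-en-1-ol F4. Ac2O/pyridine gives 29.

**Step 18.**
- Risks: compound 16 carries both a boronate and a bromide, so head-to-tail self-coupling can compete with the wanted cross-coupling under basic conditions. Aqueous base can also hydrolyse the butenolide or the acetate.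
- Fallback: it inverts the polarity of the partners and works without base (Stille coupling). It sets out from 16 and 29 and comes back at 30.
- Iododeboronation of 16 with retention (NaOMe, then ICl, THF, −78 °C) gives (5Z)-3-bromo-5-[(2E,4E)-5-iodo-2-methylpenta-2,4-dien-1-ylidene]furan-2(5H)-one F7, which holds only electrophilic sites.
- Palladium-catalysed stannylation of 29 with hexabutylditin gives (1R)-3,5,5-trimethyl-4-[(3E,5E)-3-methyl-6-(tributylstannyl)hexa-3,5-dien-1-yn-1-yl]cyclohex-3-en-1-yl acetate F8.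
- Pd2(dba)3/AsPh3 in NMP at 23 °C then couples F8 at the C–I bond of F7 and leaves the α-bromide, giving 30.

**Step 15.**
- Risks: the ylide may attack the ester or act as a base. The pentacoordinate oxaphospholane form of 22 may resist lactonisation, so the salt may be obtained impure.
- Fallback: it forms the C4–C5 bond with a phosphorus-free carbon nucleophile and brings phosphorus in last by SN2 displacement. It sets out from 19 and comes back at 23.
- Vinylmagnesium bromide with catalytic CuI (THF, −30 °C) opens 19 at the CH2 terminus, and the alkoxide lactonises to (5R)-3,3-dimethyl-5-(prop-2-en-1-yl)oxolan-2-one F5.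
- Markovnikov addition of HBr (HBr/AcOH, 0 °C) gives (5S)-5-(2-bromopropyl)-3,3-dimethyloxolan-2-one F6.
- PPh3 in MeCN at 100 °C (sealed tube) gives 23.

Further compounds
F1 | step 17 | (5S)-5-[2-(diphenylphosphoryl)propyl]-3,3-dimethyloxolan-2-one | O=C1O[C@H](CC(C)P(=O)(c2ccccc2)c2ccccc2)CC1(C)C
F2 | step 17 | (4S)-2-(diphenylphosphoryl)-4-hydroxy-2,6,6-trimethylcyclohexan-1-one | O[C@@H]1CC(C)(P(=O)(c2ccccc2)c2ccccc2)C(=O)C(C)(C)C1
F3 | step 17 | (4S)-2-(diphenylphosphoryl)-1-[(3E,5E)-6-iodo-3-methylhexa-3,5-dien-1-yn-1-yl]-2,6,6-trimethylcyclohexane-1,4-diol | O[C@@H]1CC(C)(P(=O)(c2ccccc2)c2ccccc2)C(O)(C#C/C(C)=C/C=C/I)C(C)(C)C1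
F4 | step 17 | (1R)-4-[(3E,5E)-6-iodo-3-methylhexa-3,5-dien-1-yn-1-yl]-3,5,5-trimethylcyclohex-3-en-1-ol | O[C@@H]1CC(C)=C(C#C/C(C)=C/C=C/I)C(C)(C)C1
F5 | step 15 | (5R)-3,3-dimethyl-5-(prop-2-en-1-yl)oxolan-2-one | C=CC[C@@H]1CC(C)(C)C(=O)O1
F6 | step 15 | (5S)-5-(2-bromopropyl)-3,3-dimethyloxolan-2-one | CC(Br)C[C@@H]1CC(C)(C)C(=O)O1
F7 | step 18 | (5Z)-3-bromo-5-[(2E,4E)-5-iodo-2-methylpenta-2,4-dien-1-ylidene]furan-2(5H)-one | I/C=C/C=C(C)/C=C1C=C(Br)C(=O)O/1
F8 | step 18 | (1R)-3,5,5-trimethyl-4-[(3E,5E)-3-methyl-6-(tributylstannyl)hexa-3,5-dien-1-yn-1-yl]cyclohex-3-en-1-yl acetate | CC(=O)O[C@@H]1CC(C)=C(C#C/C(C)=C/C=C/[Sn](CCCC)(CCCC)CCCC)C(C)(C)C1
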